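**Retrosynthetic overview**
- The strategy rests on one feature: the strained 12-membered ring (phenanthrene C4, C4a, C4b, C5, C6, two carbons of ring C, the CH2CH2 bridge, three carbons of ring D) is an unstrained 16-membered tetra-aryl cyclophane that lacks only the C4a–C4b bond and has the phenanthrene C9=C10 bond as its cis-stilbene bridge.
- Last disconnections: the three phenols (isopropyl ethers, BCl3), then the C4a–C4b bond by oxidative 6π photocyclisation across the macrocycle, which makes central ring B and the 12-membered ring in one event.
- The 16-membered ring is opened at C9=C10 (intramolecular McMurry coupling of a tetra-aryl dialdehyde).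
- The open chain is cut at the two biaryl bonds (Suzuki couplings: ring E to ring D at an iodide, ring A to ring C at a hindered bromide) and at the CH2CH2 bridge (Wittig, then diimide), giving four purchased benzene rings.
- Ring order: four bought arenes, then the 16-membered ring (McMurry), then ring B together with the 12-membered ring (photocyclisation).

Key step: step 15

Assumption: the target has no stereocentre and the twist of the bridged phenanthrene is unspecified, so racemic material is made. Phenanthrene numbering: ring E = C1–C4 (chlorophenol ring), ring A = C5–C8 (anisole ring), ring C = chlorophenol ring on C6, ring D = phenol ring on C4.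

**Route**

Step 1
Reactants: 1 4-hydroxy-3-iodobenzaldehyde
Product: 2 3-iodo-4-isopropoxybenzaldehyde
Conditions: 2-bromopropane, K2CO3, DMF, 60 °C
Reagents that add atoms: 2-bromopropane CC(C)Br
Why: Williamson etherification of the phenoxide; the isopropyl ether should survive base, palladium, low-valent titanium and light and can later be removed by BCl3 beside a methyl ether.

Step 2
Reactants: 2 3-iodo-4-isopropoxybenzaldehyde
Product: 3 (3-iodo-4-isopropoxyphenyl)methanol
Conditions: NaBH4, MeOH, 0 °C
Reagents that add atoms: none
Why: Borohydride reduction of the aldehyde, to which the aryl iodide and the ether are inert.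

Step 3
Reactants: 3 (3-iodo-4-isopropoxyphenyl)methanol
Product: 4 4-(bromomethyl)-2-iodo-1-isopropoxybenzene
Conditions: PBr3, CH2Cl2, 0 °C
Reagents that add atoms: phosphorus tribromide BrP(Br)Br
Why: Activation of the benzylic alcohol as a phosphite ester and SN2 displacement by bromide; the electron-rich bromide is used at once.

Step 4
Reactants: 4 4-(bromomethyl)-2-iodo-1-isopropoxybenzene
Product: 5 (3-iodo-4-isopropoxybenzyl)triphenylphosphonium bromide
Conditions: PPh3, toluene, 100 °C
Reagents that add atoms: triphenylphosphine c1ccc(cc1)P(c1ccccc1)c1ccccc1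
Why: SN2 quaternisation of the phosphine by the benzylic bromide; the salt should crystallise from toluene.

Step 5
Reactants: 6 2-bromo-4-chlorophenol
Product: 7 2-bromo-4-chloro-1-isopropoxybenzene
Conditions: 2-bromopropane, K2CO3, DMF, 60 °C
Reagents that add atoms: 2-bromopropane CC(C)Br
Why: Williamson etherification of the phenoxide.

Step 6
Reactants: 7 2-bromo-4-chloro-1-isopropoxybenzene
Product: 9 2-bromo-6-chloro-3-isopropoxybenzaldehyde, via aryllithium 8 (not isolated)
Conditions: LiN(iPr)2, THF, −78 °C; DMF, −78 °C; then H2O
Reagents that add atoms: N,N-dimethylformamide CN(C)C=O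
Why: Directed ortho-metalation: the hydrogen flanked by Br and Cl is the most acidic, the amide base does not exchange halogen and the 2,6-dihaloaryllithium is stable at −78 °C, so formylation puts CHO exactly between the halogens, a pattern that electrophilic bromination of a preformed hydroxybenzaldehyde would not be expected to give cleanly because attack at the other ortho position of the phenol competes.

Step 7
Reactants: 5 (3-iodo-4-isopropoxybenzyl)triphenylphosphonium bromide; 9 2-bromo-6-chloro-3-isopropoxybenzaldehyde
Product: 11 1-(2-bromo-6-chloro-3-isopropoxyphenyl)-2-(3-iodo-4-isopropoxyphenyl)ethene (E/Z mixture), via phosphonium ylide 10 (not isolated)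
Conditions: NaN(SiMe3)2, THF, 0 °C; then 9, 0 °C to rt
Reagents that add atoms: none
Why: Wittig olefination of the electron-poor, doubly ortho-substituted aldehyde with the semistabilised benzylic ylide; the olefin geometry is irrelevant because the double bond is reduced next.

Step 8
Reactants: 11 stilbene of rings C and D (E/Z mixture)
Product: 12 1-(2-bromo-6-chloro-3-isopropoxyphenyl)-2-(3-iodo-4-isopropoxyphenyl)ethane
Conditions: p-toluenesulfonyl hydrazide, NaOAc, DME/H2O, reflux
Reagents that add atoms: none
Why: Diimide reduction: diimide released from the sulfonyl hydrazide delivers H2 concertedly to the C=C bond and leaves the C–I, C–Br and C–Cl bonds alone, which catalytic hydrogenation would endanger.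

Step 9
Reactants: 13 3-bromo-5-chloro-4-hydroxybenzaldehyde
Product: 14 3-bromo-5-chloro-4-isopropoxybenzaldehyde
Conditions: 2-bromopropane (excess), K2CO3, DMF, 70 °C
Reagents that add atoms: 2-bromopropane CC(C)Br
Why: Williamson etherification; the acidic, doubly ortho-halogenated phenoxide is a weak nucleophile, hence warm DMF and excess alkyl bromide.

Step 10
Reactants: 14 3-bromo-5-chloro-4-isopropoxybenzaldehyde
Product: 15 3-chloro-4-isopropoxy-5-(4,4,5,5-tetramethyl-1,3,2-dioxaborolan-2-yl)benzaldehyde
Conditions: B2pin2, PdCl2(dppf), KOAc, dioxane, 85 °C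
Reagents that add atoms: bis(pinacolato)diboron CC1(C)OB(OC1(C)C)B1OC(C)(C)C(C)(C)O1
Why: Miyaura borylation; with this catalyst oxidative addition to C–Br is far faster than to C–Cl and the weak acetate base does not start a Suzuki homocoupling, while the aldehyde is tolerated.

Step 11
Reactants: 12 bibenzyl of rings C and D; 15 ring E boronate
Product: 16 triaryl aldehyde (12 with the ring D iodide replaced by the 3-chloro-5-formyl-2-isopropoxyphenyl group; ring C bromide intact)
Conditions: Pd(PPh3)4, Na2CO3, DME/H2O, 60 °C
Reagents that add atoms: none
Why: Suzuki–Miyaura coupling in which the triphenylphosphine catalyst inserts into the aryl iodide far faster than into the bromide shielded by OiPr and the CH2CH2 chain or into the chlorides, so only the ring D position should couple.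

Step 12
Reactants: 17 4-bromo-3-methoxybenzaldehyde
Product: 18 3-methoxy-4-(4,4,5,5-tetramethyl-1,3,2-dioxaborolan-2-yl)benzaldehyde
Conditions: B2pin2, PdCl2(dppf), KOAc, dioxane, 85 °C
Reagents that add atoms: bis(pinacolato)diboron CC1(C)OB(OC1(C)C)B1OC(C)(C)C(C)(C)O1
Why: Miyaura borylation of an unhindered, aldehyde-activated aryl bromide.

Step 13
Reactants: 16 triaryl aldehyde with ring C bromide; 18 ring A boronate
Product: 19 open tetra-aryl dialdehyde (16 with the ring C bromide replaced by the 4-formyl-2-methoxyphenyl group)
Conditions: Pd(OAc)2, SPhos, K3PO4, toluene/H2O, 70 °C, 1.1 equiv of 18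
Reagents that add atoms: none
Why: Suzuki–Miyaura coupling with a bulky electron-rich biarylphosphine, which permits oxidative addition and reductive elimination at a biaryl with three ortho substituents; both chlorides are electron-rich and ortho-substituted, so the C–Br bond should react first at this temperature with near-stoichiometric boronate.

Step 14
Reactants: 19 open tetra-aryl dialdehyde
Product: 20 16-membered cyclophane cis-stilbene tri-isopropyl ether (rings E and A joined by (Z)-CH=CH in place of the two formyl groups)
Conditions: TiCl4, Zn, pyridine, THF, reflux; 19 added slowly by syringe pump (high dilution)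
Reagents that add atoms: none
Why: Intramolecular McMurry coupling: the two aryl aldehydes are reductively joined and deoxygenated on low-valent titanium, driven by Ti–O bond formation; slow addition favours the unstrained 16-membered ring, which accommodates the cis olefin, aryl chlorides and ethers are inert, and any trans isomer is corrected by the light of the next step.

Step 15
Reactants: 20 16-membered cyclophane cis-stilbene tri-isopropyl ether
Product: 22 bridged phenanthrene tri-isopropyl ether (the target with its three OH groups as OiPr), via trans-4a,4b-dihydrophenanthrene 21 (not isolated)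
Conditions: hν (medium-pressure Hg lamp, Pyrex filter), I2 (1.1 equiv), propylene oxide (excess), degassed toluene, dilute, rt
Reagents that add atoms: none
Why: Light excites the cis-stilbene of 20, and the hexatriene made of ring E C4a (the inner CH between the olefin-bearing and the ring D-bearing carbons), C10a, C10, C9, C8a and ring A C4b (the CH ortho to the olefin carbon and para to OMe) undergoes conrotatory 6π electrocyclisation to the trans-4a,4b-dihydrophenanthrene 21, from which iodine removes both hydrogens while propylene oxide takes up the HI, so that aromatisation is irreversible and neither acid nor reductant builds up. The closest known reaction type is the Mallory oxidative photocyclisation of stilbenes to phenanthrenes in its iodine and propylene oxide form, which has also been applied to macrocyclic stilbenes (stilbenophanes to phenanthrenophanes). Ring B closes as a six-membered ring by electrocyclisation, whereas the 12-membered ring is not closed end to end: it arises by transannular contraction of the 16-membered ring when the C4a–C4b bond forms. The two sp3 centres of 21 are trans through the conrotatory excited-state course and disappear on oxidation, so no stereocentre remains and the twisted product forms as a racemate. The step needs regioselectivity, which the substrate secures: on ring E only the inner CH points into the macrocycle, since closure at the CH next to chlorine would oblige the seven-atom tether (three ring D carbons, CH2CH2, two ring C carbons) to reach from C2 to C6, and on ring A closure at the CH beside OMe would push OMe into the bay against the C4 aryl group. It also needs the stilbene chromophore to react in preference to the C–Cl bonds, which the Pyrex cut-off secures, and the strain of the product is paid for by the photon and the aromatisation, not by a ground-state macrocyclisation.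

Step 16
Reactants: 22 bridged phenanthrene tri-isopropyl ether
Product: 23 CNP0310669.0 (target)
Conditions: BCl3, CH2Cl2, −78 to 0 °C; then H2O
Reagents that add atoms: none
Why: Lewis-acid ether cleavage: BCl3 binds the ether oxygens and the secondary isopropyl groups leave as 2-chloropropane at low temperature, whereas the methyl ether, which cannot ionise, and the aryl chlorides are kept.

**Compound list**
1 | 4-hydroxy-3-iodobenzaldehyde (ring D) | O=Cc1ccc(O)c(I)c1 | starting material
2 | 3-iodo-4-isopropoxybenzaldehyde | O=Cc1ccc(OC(C)C)c(I)c1 | intermediate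
3 | (3-iodo-4-isopropoxyphenyl)methanol | OCc1ccc(OC(C)C)c(I)c1 | intermediate
4 | 4-(bromomethyl)-2-iodo-1-isopropoxybenzene | BrCc1ccc(OC(C)C)c(I)c1 | intermediate
5 | (3-iodo-4-isopropoxybenzyl)triphenylphosphonium bromide | CC(C)Oc1ccc(C[P+](c2ccccc2)(c2ccccc2)c2ccccc2)cc1I.[Br-] | intermediate
6 | 2-bromo-4-chlorophenol (ring C) | Oc1ccc(Cl)cc1Br | starting material
7 | 2-bromo-4-chloro-1-isopropoxybenzene | CC(C)Oc1ccc(Cl)cc1Br | intermediate
8 | (2-bromo-6-chloro-3-isopropoxyphenyl)lithium | CC(C)Oc1ccc(Cl)c([Li])c1Br | intermediate (not isolated)
9 | 2-bromo-6-chloro-3-isopropoxybenzaldehyde | O=Cc1c(Br)c(OC(C)C)ccc1Cl | intermediate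
10 | (3-iodo-4-isopropoxybenzylidene)triphenylphosphorane | CC(C)Oc1ccc(C=P(c2ccccc2)(c2ccccc2)c2ccccc2)cc1I | intermediate (not isolated)
11 | 1-(2-bromo-6-chloro-3-isopropoxyphenyl)-2-(3-iodo-4-isopropoxyphenyl)ethene, E/Z mixture | CC(C)Oc1ccc(C=Cc2c(Cl)ccc(OC(C)C)c2Br)cc1I | intermediate
12 | 1-(2-bromo-6-chloro-3-isopropoxyphenyl)-2-(3-iodo-4-isopropoxyphenyl)ethane | CC(C)Oc1ccc(CCc2c(Cl)ccc(OC(C)C)c2Br)cc1I | intermediate
13 | 3-bromo-5-chloro-4-hydroxybenzaldehyde (ring E) | O=Cc1cc(Cl)c(O)c(Br)c1 | starting material
14 | 3-bromo-5-chloro-4-isopropoxybenzaldehyde | O=Cc1cc(Cl)c(OC(C)C)c(Br)c1 | intermediate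
15 | 3-chloro-4-isopropoxy-5-(pinacolboryl)benzaldehyde | O=Cc1cc(Cl)c(OC(C)C)c(B2OC(C)(C)C(C)(C)O2)c1 | intermediate
16 | triaryl aldehyde (rings E, D, C; ring C bromide intact) | O=Cc1cc(Cl)c(OC(C)C)c(-c2cc(CCc3c(Cl)ccc(OC(C)C)c3Br)ccc2OC(C)C)c1 | intermediate
17 | 4-bromo-3-methoxybenzaldehyde (ring A) | COc1cc(C=O)ccc1Br | starting material
18 | 3-methoxy-4-(pinacolboryl)benzaldehyde | COc1cc(C=O)ccc1B1OC(C)(C)C(C)(C)O1 | intermediate
19 | open tetra-aryl dialdehyde | O=Cc1cc(Cl)c(OC(C)C)c(-c2cc(CCc3c(Cl)ccc(OC(C)C)c3-c3ccc(C=O)cc3OC)ccc2OC(C)C)c1 | intermediate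
20 | 16-membered cyclophane cis-stilbene tri-isopropyl ether | COc1cc2ccc1-c1c(OC(C)C)ccc(Cl)c1CCc1ccc(OC(C)C)c(c1)-c1cc(cc(Cl)c1OC(C)C)/C=C\2 | intermediate
21 | trans-4a,4b-dihydrophenanthrene (racemic, relative configuration shown) | COC1=CC2=CC=C3C=C(Cl)C(OC(C)C)=C4[C@H]3[C@@H]2C=C1-c1c(OC(C)C)ccc(Cl)c1CCc1ccc(OC(C)C)c-4c1 | intermediate (not isolated)
22 | bridged phenanthrene tri-isopropyl ether | COc1cc2ccc3cc(Cl)c(OC(C)C)c4c3c2cc1-c1c(OC(C)C)ccc(Cl)c1CCc1ccc(OC(C)C)c-4c1 | intermediate
23 | CNP0310669.0 | COc1cc2ccc3cc(Cl)c(O)c4c3c2cc1-c1c(O)ccc(Cl)c1CCc1ccc(O)c-4c1 | target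

**Summary**
Total step count: 16.
Longest linear sequence: 11 steps (steps 1, 2, 3, 4, 7, 8, 11, 13, 14, 15, 16, from 1).

**Steps most likely to fail**

1. Step 15. The excited stilbene may only interconvert its olefin isomers because the strained dihydrophenanthrene reverts faster than iodine traps it, closure may take place at the ring A CH beside OMe, or C–Cl bonds may be photolysed. The fallback closes the same C4a–C4b bond in the ground state by an aryl radical; it sets out from 16 and comes back at 22. Bought 2-bromo-5-methoxybenzaldehyde F1 would be iodinated at the free position ortho to OMe and para to CHO (N-iodosuccinimide, CF3CO2H) to 2-bromo-4-iodo-5-methoxybenzaldehyde F2. The hindered bromide of 16 would be converted into the pinacol boronate F3 (B2pin2, Pd(OAc)2, SPhos, KOAc, dioxane). Suzuki coupling of F3 with F2 at the iodide (Pd(PPh3)4, Ba(OH)2, DME/H2O, 60 °C) should give the bromo dialdehyde F4. McMurry coupling as in step 14 should give the 16-membered cis-stilbene F5, with bromine on ring A at the future C4b. Bu3SnH with azobisisobutyronitrile in toluene at reflux would then generate the ring A aryl radical, which adds to the inner CH of ring E, and loss of the hydrogen atom re-aromatises to 22.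

2. Step 14. Oligomerisation may outrun ring closure, the coupling may stop at the pinacol stage, or chlorine may be lost reductively on the titanium surface. The fallback replaces carbonyl coupling by olefin metathesis; it sets out from 19 and comes back at 20. Double Wittig methylenation of 19 (MePPh3Br, KOC(CH3)3, THF) should give the bis-styrene F6. Ring-closing metathesis with second-generation Grubbs catalyst RuCl2(PCy3)(H2IMes)(=CHPh) in dilute toluene at 80 °C under an argon sweep expels ethylene and should give 20; any trans isomer is corrected by the light of step 15.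

3. Step 13. Palladium may insert into a C–Cl bond in competition with the shielded C–Br bond, or boronate 18 may be protodeboronated while the slow coupling waits. The fallback makes the crowded ring A to ring C bond first, on the small aldehyde 9 whose bromide is activated by the ortho formyl group, and builds the chain afterwards; it sets out from 17 and 9 and comes back at 19. Acetalisation of 17 (ethylene glycol, TsOH, toluene, water removal) gives the dioxolane F7, and Miyaura borylation (B2pin2, PdCl2(dppf), KOAc) gives the boronate F8. Suzuki coupling of F8 with 9 (Pd(PPh3)4, K3PO4, DME/H2O, 85 °C) should give the biaryl aldehyde F9. Wittig reaction with ylide 10 gives the stilbene F10, and diimide reduction as in step 8 gives the bibenzyl F11. Suzuki coupling of F11 with 15 at the iodide as in step 11 gives the acetal aldehyde F12, and aqueous HCl in THF frees the second aldehyde to give 19.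

Further compounds
F1 | step 15 | 2-bromo-5-methoxybenzaldehyde (bought) | COc1ccc(Br)c(C=O)c1
F2 | step 15 | 2-bromo-4-iodo-5-methoxybenzaldehyde | COc1cc(C=O)c(Br)cc1I
F3 | step 15 | triaryl aldehyde with pinacol boronate on ring C | O=Cc1cc(Cl)c(OC(C)C)c(-c2cc(CCc3c(Cl)ccc(OC(C)C)c3B3OC(C)(C)C(C)(C)O3)ccc2OC(C)C)c1
F4 | step 15 | open tetra-aryl dialdehyde with bromine on ring A ortho to its formyl group | O=Cc1cc(Cl)c(OC(C)C)c(-c2cc(CCc3c(Cl)ccc(OC(C)C)c3-c3cc(Br)c(C=O)cc3OC)ccc2OC(C)C)c1
F5 | step 15 | 16-membered cyclophane cis-stilbene with bromine on ring A at the future C4b | COc1cc2c(Br)cc1-c1c(OC(C)C)ccc(Cl)c1CCc1ccc(OC(C)C)c(c1)-c1cc(cc(Cl)c1OC(C)C)/C=C\2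
F6 | step 14 | open tetra-aryl bis-styrene | C=Cc1cc(Cl)c(OC(C)C)c(-c2cc(CCc3c(Cl)ccc(OC(C)C)c3-c3ccc(C=C)cc3OC)ccc2OC(C)C)c1
F7 | step 13 | 2-(4-bromo-3-methoxyphenyl)-1,3-dioxolane | COc1cc(C2OCCO2)ccc1Br
F8 | step 13 | 2-[3-methoxy-4-(pinacolboryl)phenyl]-1,3-dioxolane | COc1cc(C2OCCO2)ccc1B1OC(C)(C)C(C)(C)O1
F9 | step 13 | 6-chloro-2-[4-(1,3-dioxolan-2-yl)-2-methoxyphenyl]-3-isopropoxybenzaldehyde | COc1cc(C2OCCO2)ccc1-c1c(OC(C)C)ccc(Cl)c1C=O
F10 | step 13 | stilbene of the ring A–ring C biaryl and ring D (E/Z mixture) | COc1cc(C2OCCO2)ccc1-c1c(OC(C)C)ccc(Cl)c1C=Cc1ccc(OC(C)C)c(I)c1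
F11 | step 13 | bibenzyl of the ring A–ring C biaryl and ring D with ring D iodide | COc1cc(C2OCCO2)ccc1-c1c(OC(C)C)ccc(Cl)c1CCc1ccc(OC(C)C)c(I)c1
F12 | step 13 | open tetra-aryl aldehyde with ring A formyl group as dioxolane | COc1cc(C2OCCO2)ccc1-c1c(OC(C)C)ccc(Cl)c1CCc1ccc(OC(C)C)c(c1)-c1cc(C=O)cc(Cl)c1OC(C)C
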